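**Strategy.** The seven-membered ring (C5–C6–C7–C8–C9–C10–C11) is opened at C6–C7. Quaternary C6 carries the carboxyl-level carbon (later CH2O-angeloyl) and is bonded to the C7 carbinol, a β-hydroxy ester unit. One samarium-enolate aldol closure, from an α-bromo ester on C5 and an aldehyde three carbons out from C10, therefore forms the bond, the ring and both stereocentres (C6, C7). The precursor is a 4-methylbicyclo[3.1.1]hept-3-en-2-one (enone ring C1–C4, C10, C11; cyclobutane C4, C5, C11, C10) whose two arms stand on the same cyclobutane face. It comes from an intramolecular vinylketene–alkene cycloaddition steered by an allylic silyloxy stereocentre.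

Key step: step 19

Numbering (target atoms): C1 ketone; C2=C3 with CH3 on C3; C4 and C11 bridgeheads; C5 (bears C6) and C10 (bears CH3 and C9) are the one-carbon bridges; C6 quaternary; C7 CH–OAc; C8 CH2; C9 CH–O. On C5 and C10, syn means towards the C1–C3 bridge and anti away from it; the "C5 face" of C1 is the side of that bridge turned to C5.
Abbreviations: TBDPS = tert-butyldiphenylsilyl, TES = triethylsilyl, TBS = tert-butyldimethylsilyl, DMP = 1,1,1-triacetoxy-1,1-dihydro-1,2-benziodoxol-3(1H)-one.
Remark 1: bromides 18–24 are drawn as one C6 epimer; bromination may give both, and both give the same planar samarium enolate.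
Remark 2: the carboxyl carbon is carried as a methyl ester, because an ester on quaternary C6 must later be reduced by hydride; the bromide is installed while C1 is still an alcohol, because an ester enolate at C6 beside a C1 ketone can open the cyclobutane by retro-Michael cleavage.
Remark 3: the only methyl-bearing quaternary ring carbon is C10, the carbon that also carries C9; C4 next to the enone alkene is a CH, and the core is built accordingly.

Step 1
Reactants: 1 ethyl (E)-3-methyl-4-oxobut-2-enoate
Product: 2 ethyl (E)-4-hydroxy-3-methylbut-2-enoate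
Conditions: NaBH4, EtOH, −20 °C
Reagents that add atoms: none
Why: Borohydride carbonyl reduction takes the aldehyde 1,2 far faster than the conjugated ester and leaves the E alkene untouched.

Step 2
Reactants: 2 ethyl (E)-4-hydroxy-3-methylbut-2-enoate
Product: 3 ethyl (E)-4-[(tert-butyldiphenylsilyl)oxy]-3-methylbut-2-enoate
Conditions: TBDPSCl, imidazole, DMF, rt
Reagents that add atoms: tert-butyl(chloro)diphenylsilane CC(C)(C)[Si](Cl)(c1ccccc1)c1ccccc1
Why: Silylation of the primary allylic alcohol gives a bulky ether that is stable to hydride, base and heat until step 14.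

Step 3
Reactants: 3 ethyl (E)-4-[(tert-butyldiphenylsilyl)oxy]-3-methylbut-2-enoate
Product: 4 (E)-4-[(tert-butyldiphenylsilyl)oxy]-3-methylbut-2-en-1-ol
Conditions: DIBAL-H (2.2 equiv), CH2Cl2, −78 °C
Reagents that add atoms: none
Why: DIBAL-H reduction of the α,β-unsaturated ester goes 1,2 to the allylic alcohol at low temperature without touching the silyl ether or the alkene geometry.

Step 4
Reactants: 4 (E)-4-[(tert-butyldiphenylsilyl)oxy]-3-methylbut-2-en-1-ol
Product: 5 (E)-4-[(tert-butyldiphenylsilyl)oxy]-3-methylbut-2-enal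
Conditions: MnO2, CH2Cl2, rt
Reagents that add atoms: none
Why: Allylic oxidation with MnO2 stops at the enal and keeps the E geometry, which places CH2OSi trans to the formyl carbon as the cycloaddition of step 9 requires.

Step 5
Reactants: 6 methyl 3-methylbut-2-enoate
Product: 7 tert-butyl[(1-methoxy-3-methylbuta-1,3-dien-1-yl)oxy]dimethylsilane
Conditions: LDA, THF, −78 °C; TBSCl, DMPU, −78 °C → rt
Reagents that add atoms: tert-butyl(chloro)dimethylsilane CC(C)(C)[Si](C)(C)Cl
Why: γ-Deprotonation of the β,β-dimethylacrylate and O-silylation of the extended enolate (silyl ketene acetal formation) give the dienolate needed for the vinylogous aldol.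

Step 6
Reactants: 5 (E)-4-[(tert-butyldiphenylsilyl)oxy]-3-methylbut-2-enal; 7 tert-butyl[(1-methoxy-3-methylbuta-1,3-dien-1-yl)oxy]dimethylsilane
Product: 8 methyl (2E,5S,6E)-8-[(tert-butyldiphenylsilyl)oxy]-5-hydroxy-3,7-dimethylocta-2,6-dienoate
Conditions: SiCl4 (1.1 equiv), chiral bisphosphoramide C51H52N6O2P2 (two N,N'-dimethyl-1,1'-binaphthyl-2,2'-diamine phosphoramide units joined through N,N'-dimethylpentane-1,5-diamine; 5 mol %; the enantiomer that directs Si-face attack), CH2Cl2, −78 °C; aq. NaHCO3/KF
Reagents that add atoms: none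
Why: In this vinylogous Mukaiyama aldol addition the dienolate attacks through its γ-carbon (E enoate, ester trans to the chain) on the Si face of the enal selected by the catalyst, which sets the 5S carbinol that becomes C1 and later controls the absolute configuration of the bicycle.

Step 7
Reactants: 8 methyl (2E,5S,6E)-8-[(tert-butyldiphenylsilyl)oxy]-5-hydroxy-3,7-dimethylocta-2,6-dienoate
Product: 9 methyl (2E,5S,6E)-8-[(tert-butyldiphenylsilyl)oxy]-3,7-dimethyl-5-[(triethylsilyl)oxy]octa-2,6-dienoate
Conditions: TESCl, imidazole, DMF, 0 °C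
Reagents that add atoms: chlorotriethylsilane CC[Si](Cl)(CC)CC
Why: Silylation of the secondary allylic alcohol as the acid-labile triethylsilyl ether allows its later removal in the presence of the primary TBDPS ether.

Step 8
Reactants: 9 methyl (2E,5S,6E)-8-[(tert-butyldiphenylsilyl)oxy]-3,7-dimethyl-5-[(triethylsilyl)oxy]octa-2,6-dienoate
Product: 10 (2E,5S,6E)-8-[(tert-butyldiphenylsilyl)oxy]-3,7-dimethyl-5-[(triethylsilyl)oxy]octa-2,6-dienoic acid
Conditions: KOSiMe3, THF, rt; then aq. KHSO4 to pH 4, 0 °C
Reagents that add atoms: potassium trimethylsilanolate C[Si](C)(C)[O-].[K+]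
Why: Anhydrous silanolate cleavage of the methyl ester (nucleophilic ester cleavage) frees the acid under conditions that spare both silyl ethers and do not cause vinylogous β-elimination of the 5-silyloxy group.

Step 9
Reactants: 10 (2E,5S,6E)-8-[(tert-butyldiphenylsilyl)oxy]-3,7-dimethyl-5-[(triethylsilyl)oxy]octa-2,6-dienoic acid
Product: 13 7-{[(tert-butyldiphenylsilyl)oxy]methyl}-7-methyl-2-methylidene-4-[(triethylsilyl)oxy]bicyclo[3.1.1]heptan-6-one (C5 ketone; C1–OTES on the C5 face; C10 CH3 syn and CH2OTBDPS anti), via acid chloride 11 (not isolated), via vinylketene 12 (not isolated)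
Conditions: 1-chloro-N,N,2-trimethylprop-1-en-1-amine, CH2Cl2, 0 °C; then slow addition to Et3N, toluene, 110 °C (0.01 M)
Reagents that add atoms: none
Why: In this intramolecular vinylketene–alkene [2+2] cycloaddition, 1,4-dehydrochlorination of the E acid chloride through its cis methyl gives vinylketene 12, whose carbonyl carbon bonds to the alkene CH and whose α-carbon bonds to the disubstituted carbon (crossed mode, the known route from dienoyl chlorides to bicyclo[3.1.1]heptan-6-ones); suprafacial addition to the E alkene places CH3 syn and CH2OSi anti on C10, and allylic 1,3-strain (C1–H eclipsing the alkene towards its cis methyl) makes the ketene add to the face opposite the silyloxy group, which fixes C4, C10 and C11 relative to C1 and leaves the C1 oxygen on the C5 face.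

Step 10
Reactants: 13 cycloadduct ketone
Product: 15 methyl (2E)-2-(7-{[(tert-butyldiphenylsilyl)oxy]methyl}-4-hydroxy-7-methyl-2-methylidenebicyclo[3.1.1]heptan-6-ylidene)acetate, via triethylsilyl ether 14 (not isolated)
Conditions: (MeO)2P(O)CH2CO2Me, NaH, THF, 0 → 60 °C; then PPTS, MeOH, rt
Reagents that add atoms: trimethyl phosphonoacetate COC(=O)CP(=O)(OC)OC
Why: Horner–Wadsworth–Emmons olefination of the strained, non-enolizable cyclobutanone (the phosphonate anion enters from the anti face and the ester turns away from the C1 silyloxy group) is followed by mild acid methanolysis that cleaves only the triethylsilyl ether.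

Step 11
Reactants: 15 alkylidene ester with free C1 hydroxyl
Product: 16 methyl 2-(7-{[(tert-butyldiphenylsilyl)oxy]methyl}-4-hydroxy-7-methyl-2-methylidenebicyclo[3.1.1]heptan-6-yl)acetate (C5–H syn, CH2CO2Me anti)
Conditions: SmI2 (2.5 equiv), HMPA, THF, 0 °C → rt, no added proton donor; then aq. NH4Cl
Reagents that add atoms: none
Why: In this SmI2 conjugate reduction of the α,β-unsaturated ester by single-electron transfer, the C5 carbanion keeps the ester arm in the less crowded anti position and is protonated by the only proton donor present, the C1 hydroxyl on the bridge face of C5, so hydrogen should arrive syn and set C5 with the arm anti, cis to the C10 arm.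

Step 12
Reactants: 16 saturated ester
Product: 17 methyl 2-(7-{[(tert-butyldiphenylsilyl)oxy]methyl}-4-hydroxy-7-methyl-2-methylidenebicyclo[3.1.1]heptan-6-yl)propanoate (C6 epimer mixture)
Conditions: LDA (2.2 equiv), THF, −78 °C; MeI, −78 → −30 °C
Reagents that add atoms: iodomethane CI
Why: In this enolate alkylation of the alkoxide–ester enolate dianion, C-methylation of the lithium ester enolate is far faster than O-methylation of the lithium alkoxide at low temperature, and the new C6 centre needs no control because it becomes planar again in steps 13 and 19.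

Step 13
Reactants: 17 α-methyl ester
Product: 18 methyl 2-bromo-2-(7-{[(tert-butyldiphenylsilyl)oxy]methyl}-4-hydroxy-7-methyl-2-methylidenebicyclo[3.1.1]heptan-6-yl)propanoate
Conditions: LDA (2.3 equiv), THF, −78 → −40 °C; CBr4, −78 °C
Reagents that add atoms: tetrabromomethane BrC(Br)(Br)Br
Why: Electrophilic bromination of the tertiary lithium ester enolate gives the α-bromo ester while C1 is an alkoxide and not a ketone, so that the enolate has no retro-Michael pathway into the cyclobutane.

Step 14
Reactants: 18 bromo ester silyl ether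
Product: 19 methyl 2-bromo-2-[4-hydroxy-7-(hydroxymethyl)-7-methyl-2-methylidenebicyclo[3.1.1]heptan-6-yl]propanoate
Conditions: TBAF, AcOH (1:1), THF, rt
Reagents that add atoms: none
Why: Fluoride desilylation buffered with acetic acid frees the primary alcohol without base-induced loss of HBr from the tertiary bromide or acid-induced reaction of the exocyclic alkene.

Step 15
Reactants: 19 bromo ester diol
Product: 21 methyl 2-bromo-2-(6-formyl-2,6-dimethyl-4-oxobicyclo[3.1.1]hept-2-en-7-yl)propanoate, via methylidene keto aldehyde 20 (not isolated)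
Conditions: DMP (3 equiv), pyridine, CH2Cl2, rt; then Et3N, rt
Reagents that add atoms: none
Why: Periodinane oxidation converts both alcohols (C1 to the ketone, C9 to the aldehyde), and the amine then moves the β,γ double bond of 20 into conjugation through the dienol (thermodynamic enone), while the aldehyde on quaternary C10 cannot enolize.

Step 16
Reactants: 21 enone aldehyde
Product: 22 methyl 2-bromo-2-{6-[(1R)-1-hydroxybut-3-en-1-yl]-2,6-dimethyl-4-oxobicyclo[3.1.1]hept-2-en-7-yl}propanoate
Conditions: (+)-Ipc2BOMe (from (−)-α-pinene), allylMgBr, Et2O, 0 °C → rt, Mg salts filtered; 21, Et2O, −78 °C; then HOCH2CH2NH2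
Reagents that add atoms: allylmagnesium bromide C=CC[Mg]Br
Why: In this allylboration through a closed chair transition state (Brown allylation), the borane of the (−)-α-pinene series should add allyl to the Re face of the non-enolizable aldehyde and give the 9R carbinol under reagent control, and at −78 °C it leaves the enone, the ester and the tertiary bromide alone.

Step 17
Reactants: 22 homoallylic alcohol
Product: 23 methyl 2-bromo-2-{6-[(1R)-1-[(tert-butyldimethylsilyl)oxy]but-3-en-1-yl]-2,6-dimethyl-4-oxobicyclo[3.1.1]hept-2-en-7-yl}propanoate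
Conditions: TBSOTf, 2,6-lutidine, CH2Cl2, −78 → 0 °C
Reagents that add atoms: tert-butyldimethylsilyl trifluoromethanesulfonate CC(C)(C)[Si](C)(C)OS(=O)(=O)C(F)(F)F
Why: Silylation of the hindered neopentyl-type secondary alcohol with the silyl triflate and a hindered pyridine base is fast at low temperature and too mild to enolize the enone.

Step 18
Reactants: 23 silyl ether alkene
Product: 24 methyl 2-bromo-2-{6-[(1R)-1-[(tert-butyldimethylsilyl)oxy]-3-oxopropyl]-2,6-dimethyl-4-oxobicyclo[3.1.1]hept-2-en-7-yl}propanoate (bromo ester aldehyde, the ring-closure precursor)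
Conditions: O3, CH2Cl2, pyridine (cat.), −78 °C, dye end point; then PPh3
Reagents that add atoms: ozone O=[O+][O-]
Why: Ozonolysis with reductive work-up cleaves the electron-rich monosubstituted alkene to the aldehyde, while the conjugated trisubstituted enone alkene reacts far more slowly.

Step 19
Reactants: 24 bromo ester aldehyde
Product: 26 tricyclic β-hydroxy ester (methyl ester on C6 on the C11 side, C6 methyl on the C4 side, C7–OH anti to the C9–OTBS, C1 enone), via samarium enolate 25 (not isolated)
Conditions: SmI2 (2.5 equiv), THF, −78 °C, slow addition of 24 (0.005 M); then aq. NH4Cl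
Reagents that add atoms: none
Why: Two equivalents of SmI2 cleave the C6–Br bond (electron transfer, loss of bromide, second electron transfer) to the samarium ester enolate 25, whose C6 adds to the C7 aldehyde through a samarium-bridged six-membered chair, an intramolecular Reformatsky reaction whose closest precedent is the SmI2-promoted closure of medium rings from α-bromo esters and aldehydes. The seven-membered ring C5–C6–C7–C8–C9–C10–C11 closes in the 7-exo-trig mode, helped by both arms being held 1,3-diaxial on the anti face of the cyclobutane. C6 is set by the enolate face: in the twist of the forming ring that keeps the C9 silyloxy group staggered away from the C10 methyl, the bulky samarium-bound ester should take the outward position on C6, which lies on the C11 side, and the methyl the inner one. C7 is set by the aldehyde face: the samarium bridge holds the aldehyde oxygen gauche to the ester and the 1,3-related C9 silyloxy group pushes it to the other side, so the carbinol should be anti to the C9 oxygen. The step needs reduction of the tertiary bromide in the presence of enone and aldehyde, secured by the much faster reduction of α-bromo esters at −78 °C, and it must avoid retro-Michael opening of the cyclobutane, which the covalent, weakly basic samarium enolate, the low temperature and the immediate intramolecular trapping disfavour. High dilution suppresses intermolecular aldol and pinacol coupling.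

Step 20
Reactants: 26 tricyclic β-hydroxy ester
Product: 27 tricyclic triol (C6–CH2OH, C7–OH, allylic C1–OH on the C10 side, C9–OTBS)
Conditions: LiAlH4, THF, −30 → 0 °C
Reagents that add atoms: none
Why: Hydride reduction of the methyl ester to the primary alcohol, through a C7 aluminium alkoxide that does not undergo retro-aldol at low temperature, is accompanied by 1,2-reduction of the enone from the C5 face, and the C1 carbinol centre is erased again in step 21.

Step 21
Reactants: 27 tricyclic triol
Product: 28 tricyclic enone diol (C1 ketone, C6–CH2OH, C7–OH, C9–OTBS)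
Conditions: MnO2, CH2Cl2, rt
Reagents that add atoms: none
Why: Chemoselective allylic oxidation with MnO2 returns only the allylic C1 alcohol to the enone and leaves the primary neopentyl and the secondary C7 alcohols.

Step 22
Reactants: 28 tricyclic enone diol
Product: 29 primary angelate (C6–CH2O-angeloyl, C7–OH, C9–OTBS)
Conditions: angelic acid, 2,4,6-trichlorobenzoyl chloride, Et3N, toluene, rt; then 28, toluene, 80 °C
Reagents that add atoms: angelic acid C/C=C(/C)C(=O)O
Why: Acylation with the mixed anhydride of angelic acid (Yamaguchi-type esterification run without nucleophilic catalyst) should esterify the primary alcohol in preference to the more hindered secondary C7 alcohol and avoid Z to E isomerization of the angelate.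

Step 23
Reactants: 29 primary angelate
Product: 30 angelate acetate (C7–OAc, C9–OTBS)
Conditions: Ac2O, DMAP, pyridine, CH2Cl2, rt
Reagents that add atoms: acetic anhydride CC(=O)OC(C)=O
Why: DMAP-catalysed acetylation (nucleophilic catalysis) esterifies the remaining secondary C7 alcohol while the C9 oxygen is still masked as its silyl ether.

Step 24
Reactants: 30 angelate acetate
Product: 31 C9 alcohol (C6–CH2O-angeloyl, C7–OAc, C9–OH)
Conditions: HF·pyridine, pyridine, THF, 0 °C → rt
Reagents that add atoms: none
Why: Acidic fluoride desilylation removes the secondary TBS ether without the basic conditions that could cause acyl migration or isomerize the angelate.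

Step 25
Reactants: 31 C9 alcohol
Product: 32 target triester CNP0179010.1
Conditions: 3-methylbut-2-enoic acid, 2,4,6-trichlorobenzoyl chloride, Et3N, THF, rt; then 31, DMAP, toluene, rt → 50 °C
Reagents that add atoms: 3-methylbut-2-enoic acid CC(C)=CC(=O)O
Why: Yamaguchi esterification with the mixed anhydride and DMAP acylates the hindered C9 alcohol without deconjugating the senecioate and completes the triester with all seven stereocentres in place.

**Compound list**

1 | ethyl (E)-3-methyl-4-oxobut-2-enoate | CCOC(=O)/C=C(\C)C=O | starting material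
2 | ethyl (E)-4-hydroxy-3-methylbut-2-enoate | CCOC(=O)/C=C(\C)CO | intermediate
3 | ethyl (E)-4-[(tert-butyldiphenylsilyl)oxy]-3-methylbut-2-enoate | CCOC(=O)/C=C(\C)CO[Si](c1ccccc1)(c1ccccc1)C(C)(C)C | intermediate
4 | (E)-4-[(tert-butyldiphenylsilyl)oxy]-3-methylbut-2-en-1-ol | OC/C=C(\C)CO[Si](c1ccccc1)(c1ccccc1)C(C)(C)C | intermediate
5 | (E)-4-[(tert-butyldiphenylsilyl)oxy]-3-methylbut-2-enal | O=C/C=C(\C)CO[Si](c1ccccc1)(c1ccccc1)C(C)(C)C | intermediate
6 | methyl 3-methylbut-2-enoate | COC(=O)C=C(C)C | starting material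
7 | tert-butyl[(1-methoxy-3-methylbuta-1,3-dien-1-yl)oxy]dimethylsilane (ketene acetal geometry not controlled) | C=C(C)C=C(OC)O[Si](C)(C)C(C)(C)C | intermediate
8 | methyl (2E,5S,6E)-8-[(tert-butyldiphenylsilyl)oxy]-5-hydroxy-3,7-dimethylocta-2,6-dienoate | CC(C)(C)[Si](c1ccccc1)(c1ccccc1)OC/C(C)=C/[C@@H](O)C/C(C)=C/C(=O)OC | intermediate
9 | methyl (2E,5S,6E)-8-[(tert-butyldiphenylsilyl)oxy]-3,7-dimethyl-5-[(triethylsilyl)oxy]octa-2,6-dienoate | CC(C)(C)[Si](c1ccccc1)(c1ccccc1)OC/C(C)=C/[C@@H](O[Si](CC)(CC)CC)C/C(C)=C/C(=O)OC | intermediate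
10 | (2E,5S,6E)-8-[(tert-butyldiphenylsilyl)oxy]-3,7-dimethyl-5-[(triethylsilyl)oxy]octa-2,6-dienoic acid | CC(C)(C)[Si](c1ccccc1)(c1ccccc1)OC/C(C)=C/[C@@H](O[Si](CC)(CC)CC)C/C(C)=C/C(=O)O | intermediate
11 | acid chloride of 10 | CC(C)(C)[Si](c1ccccc1)(c1ccccc1)OC/C(C)=C/[C@@H](O[Si](CC)(CC)CC)C/C(C)=C/C(Cl)=O | intermediate
12 | vinylketene, (5S,6E)-8-[(tert-butyldiphenylsilyl)oxy]-7-methyl-3-methylidene-5-[(triethylsilyl)oxy]octa-1,6-dien-1-one | CC(C)(C)[Si](c1ccccc1)(c1ccccc1)OC/C(C)=C/[C@@H](O[Si](CC)(CC)CC)CC(=C)C=C=O | intermediate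
13 | 7-{[(tert-butyldiphenylsilyl)oxy]methyl}-7-methyl-2-methylidene-4-[(triethylsilyl)oxy]bicyclo[3.1.1]heptan-6-one; C5 ketone, C1–OTES on the C5 face, C10 CH3 syn, CH2OTBDPS anti | O=C1[C@H]2[C@@H](O[Si](CC)(CC)CC)CC(=C)[C@@H]1[C@@]2(C)CO[Si](c3ccccc3)(c3ccccc3)C(C)(C)C | intermediate
14 | methyl (2E)-2-(7-{[(tert-butyldiphenylsilyl)oxy]methyl}-7-methyl-2-methylidene-4-[(triethylsilyl)oxy]bicyclo[3.1.1]heptan-6-ylidene)acetate; ester on the C4 side | COC(=O)/C=C1/[C@H]2[C@@H](O[Si](CC)(CC)CC)CC(=C)[C@@H]1[C@@]2(C)CO[Si](c3ccccc3)(c3ccccc3)C(C)(C)C | intermediate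
15 | methyl (2E)-2-(7-{[(tert-butyldiphenylsilyl)oxy]methyl}-4-hydroxy-7-methyl-2-methylidenebicyclo[3.1.1]heptan-6-ylidene)acetate; C1–OH on the C5 face | COC(=O)/C=C1/[C@H]2[C@@H](O)CC(=C)[C@@H]1[C@@]2(C)CO[Si](c3ccccc3)(c3ccccc3)C(C)(C)C | intermediate
16 | methyl 2-(7-{[(tert-butyldiphenylsilyl)oxy]methyl}-4-hydroxy-7-methyl-2-methylidenebicyclo[3.1.1]heptan-6-yl)acetate; C5–H syn, CH2CO2Me anti | COC(=O)C[C@@H]1[C@H]2[C@@H](O)CC(=C)[C@@H]1[C@@]2(C)CO[Si](c3ccccc3)(c3ccccc3)C(C)(C)C | intermediate
17 | methyl 2-(7-{[(tert-butyldiphenylsilyl)oxy]methyl}-4-hydroxy-7-methyl-2-methylidenebicyclo[3.1.1]heptan-6-yl)propanoate; C6 epimer mixture | COC(=O)C(C)[C@@H]1[C@H]2[C@@H](O)CC(=C)[C@@H]1[C@@]2(C)CO[Si](c3ccccc3)(c3ccccc3)C(C)(C)C | intermediate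
18 | methyl 2-bromo-2-(7-{[(tert-butyldiphenylsilyl)oxy]methyl}-4-hydroxy-7-methyl-2-methylidenebicyclo[3.1.1]heptan-6-yl)propanoate | COC(=O)[C@@](C)(Br)[C@@H]1[C@H]2[C@@H](O)CC(=C)[C@@H]1[C@@]2(C)CO[Si](c3ccccc3)(c3ccccc3)C(C)(C)C | intermediate
19 | methyl 2-bromo-2-[4-hydroxy-7-(hydroxymethyl)-7-methyl-2-methylidenebicyclo[3.1.1]heptan-6-yl]propanoate | COC(=O)[C@@](C)(Br)[C@@H]1[C@H]2[C@@H](O)CC(=C)[C@@H]1[C@@]2(C)CO | intermediate
20 | methyl 2-bromo-2-(7-formyl-7-methyl-2-methylidene-4-oxobicyclo[3.1.1]heptan-6-yl)propanoate | COC(=O)[C@@](C)(Br)[C@@H]1[C@H]2C(=O)CC(=C)[C@@H]1[C@@]2(C)C=O | intermediate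
21 | methyl 2-bromo-2-(6-formyl-2,6-dimethyl-4-oxobicyclo[3.1.1]hept-2-en-7-yl)propanoate; formyl anti on C10, bromo ester arm anti on C5 | COC(=O)[C@@](C)(Br)[C@@H]1[C@H]2C(=O)C=C(C)[C@@H]1[C@@]2(C)C=O | intermediate
22 | methyl 2-bromo-2-{6-[(1R)-1-hydroxybut-3-en-1-yl]-2,6-dimethyl-4-oxobicyclo[3.1.1]hept-2-en-7-yl}propanoate | COC(=O)[C@@](C)(Br)[C@@H]1[C@H]2C(=O)C=C(C)[C@@H]1[C@@]2(C)[C@H](O)CC=C | intermediate
23 | methyl 2-bromo-2-{6-[(1R)-1-[(tert-butyldimethylsilyl)oxy]but-3-en-1-yl]-2,6-dimethyl-4-oxobicyclo[3.1.1]hept-2-en-7-yl}propanoate | COC(=O)[C@@](C)(Br)[C@@H]1[C@H]2C(=O)C=C(C)[C@@H]1[C@@]2(C)[C@H](O[Si](C)(C)C(C)(C)C)CC=C | intermediate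
24 | methyl 2-bromo-2-{6-[(1R)-1-[(tert-butyldimethylsilyl)oxy]-3-oxopropyl]-2,6-dimethyl-4-oxobicyclo[3.1.1]hept-2-en-7-yl}propanoate (bicyclo[3.1.1]heptenone bromo ester aldehyde) | COC(=O)[C@@](C)(Br)[C@@H]1[C@H]2C(=O)C=C(C)[C@@H]1[C@@]2(C)[C@H](O[Si](C)(C)C(C)(C)C)CC=O | intermediate
25 | samarium ester enolate of 24 (diiodosamarium O-enolate at C6, aldehyde still free) | COC(O[Sm](I)I)=C(C)[C@@H]1[C@H]2C(=O)C=C(C)[C@@H]1[C@@]2(C)[C@H](O[Si](C)(C)C(C)(C)C)CC=O | intermediate
26 | tricyclic β-hydroxy methyl ester; C1 enone, C6 CO2Me on the C11 side and CH3 on the C4 side, C7–OH anti to C9–OTBS | COC(=O)[C@]1(C)[C@@H]2[C@H]3C(=O)C=C(C)[C@@H]2[C@@]3(C)[C@H](O[Si](C)(C)C(C)(C)C)C[C@H]1O | intermediate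
27 | tricyclic triol; C1–OH on the C10 side (expected epimer), C6–CH2OH, C7–OH, C9–OTBS | OC[C@]1(C)[C@@H]2[C@H]3[C@H](O)C=C(C)[C@@H]2[C@@]3(C)[C@H](O[Si](C)(C)C(C)(C)C)C[C@H]1O | intermediate
28 | tricyclic enone diol; C6–CH2OH, C7–OH, C9–OTBS | OC[C@]1(C)[C@@H]2[C@H]3C(=O)C=C(C)[C@@H]2[C@@]3(C)[C@H](O[Si](C)(C)C(C)(C)C)C[C@H]1O | intermediate
29 | primary angelate; C7–OH, C9–OTBS | C/C=C(/C)C(=O)OC[C@]1(C)[C@@H]2[C@H]3C(=O)C=C(C)[C@@H]2[C@@]3(C)[C@H](O[Si](C)(C)C(C)(C)C)C[C@H]1O | intermediate
30 | angelate acetate; C7–OAc, C9–OTBS | C/C=C(/C)C(=O)OC[C@]1(C)[C@@H]2[C@H]3C(=O)C=C(C)[C@@H]2[C@@]3(C)[C@H](O[Si](C)(C)C(C)(C)C)C[C@H]1OC(C)=O | intermediate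
31 | angelate acetate with free C9–OH | C/C=C(/C)C(=O)OC[C@]1(C)[C@@H]2[C@H]3C(=O)C=C(C)[C@@H]2[C@@]3(C)[C@H](O)C[C@H]1OC(C)=O | intermediate
32 | CNP0179010.1 (C6–CH2O-angeloyl, C7–OAc, C9–O-senecioyl) | C/C=C(/C)C(=O)OC[C@]1(C)[C@@H]2[C@H]3C(=O)C=C(C)[C@@H]2[C@@]3(C)[C@H](OC(=O)C=C(C)C)C[C@H]1OC(C)=O | target

**Step count and risks**

Total step count: 25. Longest linear sequence: 24 steps (1 to 32 through steps 1–4 and 6–25; step 5 is a one-step side branch).

Steps most likely to fail:

1. Step 19 (ring closure). What may go wrong is attack on the other face of the aldehyde, giving the C7 epimer; cleavage of the cyclobutane from the samarium enolate is the second danger. The fallback corrects C7 after the closure. It sets out from 24: the same closure would give the C7-epimeric hydroxy ester F1. LiAlH4 in THF should reduce it to the epimeric triol F2, and excess DMP should oxidize all three alcohols to the keto aldehyde F3 (C1 enone, C7 ketone, formyl on C6). Me4NBH(OAc)3 in AcOH/MeCN at −20 °C should first reduce the aldehyde and then, bound to the new hydroxymethyl group, deliver hydride to C7 from that face (hydroxyl-directed reduction to the anti 1,3-diol). This returns to the route at 28.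

2. Step 11 (conjugate reduction). What may go wrong is protonation of C5 from the more open anti face by a stray external proton source (poor facial selectivity); the resulting C5 epimer would lactonize onto the C1 hydroxyl. The fallback sets C5 by substitution with inversion and sets out from 13. NaBH4 in MeOH should deliver hydride to the anti face and give the syn alcohol F4, and Tf2O with pyridine gives the triflate F5. Sodium dimethyl malonate in THF/DMF should displace it from the anti side (SN2 with inversion, elimination being impossible because both β-hydrogens are bridgehead) to give the malonate F6. Krapcho dealkoxycarbonylation (LiCl, wet DMSO, 140 °C) gives the acetate F7, and PPTS in MeOH removes the triethylsilyl group. This returns to the route at 16.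

3. Step 9 (cycloaddition). What may go wrong is oligomerization of the vinylketene outrunning its addition to the alkene, which two allylic silyloxy groups make less nucleophilic. The fallback uses the more electrophilic, non-dimerizing keteniminium ion and sets out from 10. Acid chloride 11 and dimethylamine give the dimethylamide F8. Tf2O with 2,4,6-collidine in 1,2-dichloroethane at 80 °C should form the vinylketeniminium ion, which cyclizes in the same sense to the cyclobutaniminium triflate F9. Aqueous NaHCO3 hydrolyses it, and the route is rejoined at 13.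

**Further compounds**

F1 | step 19 | C7-epimeric tricyclic β-hydroxy methyl ester (C7–OH syn to C9–OTBS) | COC(=O)[C@]1(C)[C@@H]2[C@H]3C(=O)C=C(C)[C@@H]2[C@@]3(C)[C@H](O[Si](C)(C)C(C)(C)C)C[C@@H]1O
F2 | step 19 | C7-epimeric tricyclic triol | OC[C@]1(C)[C@@H]2[C@H]3[C@H](O)C=C(C)[C@@H]2[C@@]3(C)[C@H](O[Si](C)(C)C(C)(C)C)C[C@@H]1O
F3 | step 19 | tricyclic keto aldehyde (C1 enone, C7 ketone, formyl on C6, C9–OTBS) | O=C[C@]1(C)[C@@H]2[C@H]3C(=O)C=C(C)[C@@H]2[C@@]3(C)[C@H](O[Si](C)(C)C(C)(C)C)CC1=O
F4 | step 11 | 7-{[(tert-butyldiphenylsilyl)oxy]methyl}-7-methyl-2-methylidene-4-[(triethylsilyl)oxy]bicyclo[3.1.1]heptan-6-ol (C5–OH syn) | O[C@H]1[C@H]2[C@@H](O[Si](CC)(CC)CC)CC(=C)[C@@H]1[C@@]2(C)CO[Si](c3ccccc3)(c3ccccc3)C(C)(C)C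
F5 | step 11 | trifluoromethanesulfonate of F4 (C5–OTf syn) | FC(F)(F)S(=O)(=O)O[C@H]1[C@H]2[C@@H](O[Si](CC)(CC)CC)CC(=C)[C@@H]1[C@@]2(C)CO[Si](c3ccccc3)(c3ccccc3)C(C)(C)C
F6 | step 11 | dimethyl 2-(7-{[(tert-butyldiphenylsilyl)oxy]methyl}-7-methyl-2-methylidene-4-[(triethylsilyl)oxy]bicyclo[3.1.1]heptan-6-yl)malonate (malonate anti on C5) | COC(=O)C(C(=O)OC)[C@@H]1[C@H]2[C@@H](O[Si](CC)(CC)CC)CC(=C)[C@@H]1[C@@]2(C)CO[Si](c3ccccc3)(c3ccccc3)C(C)(C)C
F7 | step 11 | methyl 2-(7-{[(tert-butyldiphenylsilyl)oxy]methyl}-7-methyl-2-methylidene-4-[(triethylsilyl)oxy]bicyclo[3.1.1]heptan-6-yl)acetate | COC(=O)C[C@@H]1[C@H]2[C@@H](O[Si](CC)(CC)CC)CC(=C)[C@@H]1[C@@]2(C)CO[Si](c3ccccc3)(c3ccccc3)C(C)(C)C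
F8 | step 9 | (2E,5S,6E)-8-[(tert-butyldiphenylsilyl)oxy]-N,N,3,7-tetramethyl-5-[(triethylsilyl)oxy]octa-2,6-dienamide | CC(C)(C)[Si](c1ccccc1)(c1ccccc1)OC/C(C)=C/[C@@H](O[Si](CC)(CC)CC)C/C(C)=C/C(=O)N(C)C
F9 | step 9 | cyclobutaniminium triflate (N,N-dimethyliminium at C5 of the bicycle of 13) | C[N+](C)=C1[C@H]2[C@@H](O[Si](CC)(CC)CC)CC(=C)[C@@H]1[C@@]2(C)CO[Si](c3ccccc3)(c3ccccc3)C(C)(C)C.[O-]S(=O)(=O)C(F)(F)F
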